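**Out of reach.** Turning the whole substrate into target is impossible in the closed flasks below. The same charge also goes through a flow tank.

| flask | substrate | fresh partner | coupling partner | protic impurity | time | remark |
|---|---|---|---|---|---|---|
| gamma | 5.0 mM | 5.50 mM | 10.0 mM | 5.00 mM | 20 s | everything together in a closed stirred flask, run for 20 s |
| delta | 5.0 mM | 5.50 mM | 10.0 mM | 5.00 mM |  | one stirred flow tank at steady state, fed with the mixture as stated, mean residence time 20 s |
| zeta | 5.0 mM | 5.50 mM (fed, over 16.0 s) | 10.0 mM | 5.00 mM | 20 s | all but fresh partner at the start; fresh partner goes in evenly over 16.0 s, the run ends at 20 s |
| epsilon | 5.0 mM | 5.50 mM | 10.0 mM (fed, over 16.0 s) | 5.00 mM | 20 s | a stirred flask in which coupling partner is dosed at a steady rate over 16.0 s without added volume, worked up at 20 s |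

    fresh partner + protic impurity → quenched reagent (k1 = 1100 /M/s)
    open intermediate + second intermediate → target (k2 = 19 /M/s)
    coupling partner + fresh partner → second intermediate (k3 = 21 /M/s)
    substrate + coupling partner → open intermediate (k4 = 9.1 /M/s)
    target → over-reaction product (k5 = 1.4 × 10⁻⁴ /s)

- the set-up with the highest amount of open intermediate at the outlet or at the end, in percent of the substrate put in ("none" if the first two lie within 2 percentage points) (gamma / delta / zeta / epsilon / none)
- amount of open intermediate at the outlet or at the end, in percent of the substrate put in, gamma
- amount of open intermediate at the outlet or at the end, in percent of the substrate put in, delta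
- amount of open intermediate at the outlet or at the end, in percent of the substrate put in, zeta
- amount of open intermediate at the outlet or at the end, in percent of the substrate put in, epsilon

- the stated concentrations are those of everything mixed, before any reaction; amounts are the same in each set-up
- the feed brings no volume worth counting
- run time (gamma): 20 s

**The puzzle.** Fresh partner, at 5.50 mM, stands above substrate at 5.0 mM, and a target needs one of each. Still, protic impurity stands beside it at 5.00 mM, and its quench has the constant 1100 /M/s, far above the 21 /M/s of the step that makes second intermediate. So a charge that looks sufficient for the whole substrate may give little target, and the amount of second intermediate that leaks past the impurity is what I reckon.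

**First round.** At the start, fresh partner meets protic impurity at 5.50 /s and coupling partner at 0.210 /s, so nearly all of it is quenched at first. My first answer is the surplus over the impurity, 0.500 mM.

**Going round.** But the impurity falls, so coupling partner's share grows. The two steps split fresh partner in a ratio that doesn't contain c(fresh partner), but it does contain c(coupling partner), which falls as substrate takes coupling partner up. With c(coupling partner) held at its charge, second intermediate made equals 0.191 mM times the logarithm of charged over remaining impurity. Counted to the end of the charge, it also equals the surplus plus the impurity left over.

Putting the surplus back gives 0.864 mM, which overshoots. Putting back the mean of these two gives 0.640 mM. Second intermediate is the limiting reagent for target, so I carry the leak ceiling, second intermediate per substrate charged, 12.8%. In the closed flasks it caps target without ranking them; I don't apply it to the flow tank delta.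

**The forecast.** It names zeta best, with 65.5% for gamma, 46% for delta, 70% for zeta and 54% for epsilon. It holds that “only about 0.5 mM survives to make second intermediate”, whereas I reckon 0.640 mM.

**The result.** The best is zeta, at 70.5%, with gamma at 65.5%, epsilon at 54.2% and delta at 46.2%, so the forecast stands. Target in zeta reaches 3.44%, below the ceiling of 12.8%. By my reckoning, 87.2% of the substrate stays out of target in zeta. Left for 200 s, zeta shows open intermediate at 88.8%.

(The rate constants were drawn at random within sensible limits; the flask was simulated.)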